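## The problem

The target is a flavone, a 4H-chromen-4-one whose ring A carries a substituent on every carbon (5-OH, 6-OMe, 7-OH, 8-OMe) and whose C2 bears a symmetrical 3,4,5-trimethoxyphenyl ring B. It has no stereocentre, so the task is to place seven oxygen substituents correctly, keep two of them as free hydroxyls, and build the three-carbon bridge C2–C3–C4 between two electron-rich arenes. Late selective demethylation is unattractive because the 5-, 7- and 4'-methyl ethers would compete, so the two hydroxyls and the oxygen that becomes O1 are better carried under groups that leave without touching a methyl ether. Once its phenols are free, the pentaoxygenated ring A is easily oxidised to quinones, and its flanked methyl ethers do not tolerate strong Lewis acids. The carbonyl that becomes C4 sits between two ortho substituents and is poorly accessible to nucleophiles. The open-chain ring A precursor has a mirror plane through the acyl carbon and the para oxygen, so either ortho oxygen can become O1 and the same flavone results; an acid-induced Wessely–Moser ring opening and reclosure is degenerate for the same reason. C2 is a single carbon at the carbonyl oxidation level, lying between C3 (the methyl carbon of a ring A acetophenone) and C1' of ring B. It can therefore be delivered as carbon monoxide in a three-component coupling of a ketone enolate with an aryl iodide.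

## Retrosynthesis

**11 to 9 (O1–C2).** The pyranone ring of target 11 is opened at O1–C2, with formal addition of water across C2=C3, to give the trihydroxy 1,3-diketone 9; hemiketal 10 is the intermediate of the forward reaction. The neighbouring cut, oxidative closure of a chalcone, would expose free electron-rich phenols to an oxidant. The acid cyclodehydration asks only that a phenol adds to the ring B carbonyl and water is lost. Because ring A of 9 is symmetrical, one flavone must result.

**9 to 8 (three O–benzyl bonds).** The three phenols of 9 are masked as benzyl ethers in 8. Benzyl is preferred to methyl, which cannot be removed selectively, and to silyl, which would not survive strong base. It withstands hot methoxide, a silylamide base and palladium under CO, and leaves by neutral hydrogenolysis. The forward step must remove three benzyl groups without reducing the diketone.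

**8 to 4, 5 and 6 (C2–C3 and C2–C1').** Both bonds to C2 are cut, giving acetophenone 4, 5-iodo-1,2,3-trimethoxybenzene 5 and carbon monoxide 6; the enolate 7 of 4 is the nucleophile. A cut at C3–C4 would require attack on a ring A acyl derivative flanked by two benzyloxy groups. A cut at C2–C3 alone (Claisen condensation with a ring B ester) is comparable in length and is kept in reserve. The three-component cut uses the commercial iodide directly and asks of ring A only that its methyl ketone be deprotonated. The forward reaction must aroylate a hindered enolate on carbon.

**4 to 3 (two aryl C–OMe bonds).** The methoxy groups at C3 and C5 of the acetophenone are traced to the bromides of 3. The opposite order, starting from a 2,6-dimethoxylated phenol and adding two hydroxyls, the acetyl group and two further benzyl groups later, would take about five steps against three. The forward step is a double copper-catalysed methoxylation at positions flanked by two benzyloxy groups, with an enolisable ketone present.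

**3 to 2 (two C–Br bonds).** The bromines of 3 occupy the only two free ring positions of 2, each activated by three alkoxy groups, so there is no regiochemical question. The forward step must brominate the nucleus and not the acetyl methyl group.

**2 to 1 (ring C–acetyl bond).** Ketone 2 is cut at the bond between the ring and the acetyl carbon, leading to commercial 1,3,5-tris(benzyloxy)benzene 1, which already holds three of the five ring A oxygens under their final protecting groups. Its three free positions are equivalent, so monoacetylation has no regiochemical question. The neighbouring cut at the three O–benzyl bonds, from 2,4,6-trihydroxyacetophenone, is as short but has to force two hydrogen-bonded ortho hydroxyls to alkylate and to suppress C-benzylation of the phloroglucinol nucleus. The forward step must acylate once and must not strip or shift a benzyl group.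

## Roads not taken

**Alternative 1:** Ring A is built onto a preformed 2-aryl-4-pyranone. C4a–C5 is made by adding the metalated pyranone to a mixed squarate ester, and C8–C8a closes the ring.
- Key step: heating 2-tert-butoxy-4-hydroxy-3-methoxy-4-[4-oxo-6-(3,4,5-trimethoxyphenyl)-4H-pyran-3-yl]cyclobut-2-en-1-one A2 opens the four-membered ring to a dienylketene. A 6π electrocyclisation onto the pyranone and tautomerisation give 7-tert-butoxy-5,8-dihydroxy-6-methoxy-2-(3,4,5-trimethoxyphenyl)-4H-chromen-4-one A1.
- Merits: every ring A oxygen is placed and differentiated by construction. No aromatic substitution is needed, and nothing has to be coupled at a hindered ketone. In these respects it is better than the chosen plan.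
- Weak points: the addition must choose between two squarate carbonyls that differ only in methoxy against tert-butoxy. The pyranone must be made and metalated next to its carbonyl. A1 is a 5,8-hydroquinone, prone to oxidation to the quinone. Its 8-hydroxyl still has to be methylated selectively beside the 5-hydroxyl before the tert-butyl group is removed.
- Comparison: the differentiation it offers is not needed here, because ring A is symmetrical. The chosen plan sets against it a ring A that is bought with three of its oxygens already benzylated and reaches the target in six steps.

**Alternative 2:** The bridge is cut at C3–C4 and at the oxygen on C2, leading to a nitrile oxide and an alkyne.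
- Key step: 2,4,6-tris(benzyloxy)-3,5-dimethoxybenzonitrile oxide A4 adds to 5-ethynyl-1,2,3-trimethoxybenzene A5 to give 3-[2,4,6-tris(benzyloxy)-3,5-dimethoxyphenyl]-5-(3,4,5-trimethoxyphenyl)isoxazole A3. Reductive N–O cleavage, debenzylation and acid closure would follow.
- Merits: a di-ortho-substituted nitrile oxide does not dimerise. The cycloaddition is regioselective, needs no strong base and no CO, and is little affected by crowding on ring A. On robustness of the key step it is at least equal to the chosen plan.
- Weak points: the nitrile oxide comes from an aldehyde oxime, so the ring A building block is one carbon short of the acetophenone and needs its own preparation plus oxime formation and oxidation. A5 is a less direct ring B source than iodide 5. The isoxazole must then be unmasked, so two or three steps are added.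
- Comparison: the chosen plan sets against it that ketone 4 enters with every carbon at its final oxidation level and that 8 is the direct flavone precursor.

**Alternative 3:** Ring C is cut at C4a–C4, C8a–O1 and O1–C2.
- Key step: fluoride releases the aryne from 3-(benzyloxy)-2,4-dimethoxy-5-{[(trifluoromethyl)sulfonyl]oxy}-6-(trimethylsilyl)phenyl 2,2-dimethylpropanoate A7. The aryne inserts into the C–O bond of 3-(3,4,5-trimethoxyphenyl)prop-2-ynoic acid A8, and the resulting phenoxide adds to the ynone to give 7-(benzyloxy)-6,8-dimethoxy-4-oxo-2-(3,4,5-trimethoxyphenyl)-4H-chromen-5-yl pivalate A6.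
- Merits: it is the most convergent road. The flavone forms in one operation under mild conditions without a transition metal or a strong base.
- Weak points: A7 is a hexasubstituted benzene with five different substituents. It gives up the symmetry of ring A and would take far more steps than 4. The aryne is flanked by oxygen on both sides, so the direction of carboxylate attack rests on the small inductive difference between a pivalate and a methoxy group; the wrong sense gives an isomeric flavone. The pivalate can migrate or be cleaved, and the phenoxide can close to an aurone instead.
- Comparison: the chosen plan forms ring C in a separate step. It sets against this a symmetrical ring A precursor made in three steps and a closure that cannot give a regioisomer.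

Key step: step 4

## Route

Assumption: 9 is drawn as the open diketo form, although it should exist largely as its enol and partly as hemiketal 10; this does not affect step 6.

Step 1
Reactants: 1 1,3,5-tris(benzyloxy)benzene
Product: 2 1-[2,4,6-tris(benzyloxy)phenyl]ethanone
Conditions: AcOH (1.3 equiv), (CF3CO)2O (1.5 equiv), CH2Cl2, 0 °C to rt; aq. NaHCO3
Reagents that add atoms: acetic acid, CC(=O)O
Why: Friedel–Crafts acylation by acetyl trifluoroacetate formed in the flask; the three free positions of the phloroglucinol triether are equivalent and strongly activated, the ketone deactivates the ring against a second acylation, and no chelating Lewis acid is present that could strip an ortho benzyl ether.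

Step 2
Reactants: 2 1-[2,4,6-tris(benzyloxy)phenyl]ethanone
Product: 3 1-[2,4,6-tris(benzyloxy)-3,5-dibromophenyl]ethanone
Conditions: NBS (2.1 equiv), MeCN, 0 °C to rt, dark
Reagents that add atoms: N-bromosuccinimide, O=C1CCC(=O)N1Br
Why: Electrophilic aromatic bromination at the only two free ring positions, each ortho/para to three alkoxy groups; without acid or light the trialkoxyarene should react far faster than the acetyl methyl group or the benzylic positions.

Step 3
Reactants: 3 1-[2,4,6-tris(benzyloxy)-3,5-dibromophenyl]ethanone
Product: 4 1-[2,4,6-tris(benzyloxy)-3,5-dimethoxyphenyl]ethanone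
Conditions: NaOMe (10 equiv, solution in MeOH), CuBr (30 mol %), DMF, 110 °C, argon
Reagents that add atoms: sodium methoxide, [Na+].[O-]C
Why: Ullmann-type methoxylation by monovalent copper, a reaction type established for ring A bromides of polyoxygenated acetophenones and flavones that are flanked by two oxygens; benzyl ethers tolerate methoxide and the hindered ketone should not self-condense.

Step 4
Reactants: 4 1-[2,4,6-tris(benzyloxy)-3,5-dimethoxyphenyl]ethanone; 5 5-iodo-1,2,3-trimethoxybenzene; 6 carbon monoxide
Product: 8 1-[2,4,6-tris(benzyloxy)-3,5-dimethoxyphenyl]-3-(3,4,5-trimethoxyphenyl)propane-1,3-dione, via sodium enolate 7 (not isolated)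
Conditions: NaN(SiMe3)2 (2.1 equiv), THF, 0 °C; then 5 (1.3 equiv), Pd(OAc)2 (5 mol %), Xantphos (6 mol %), CO (about 2 bar, sealed vessel), THF/dioxane, 80 °C; aq. NH4Cl
Reagents that add atoms: none
Why: Pd(OAc)2 and the bisphosphine are reduced in the flask to zerovalent palladium, which inserts into the C–I bond of 5; CO insertion then gives an aroyl complex of divalent palladium and forms C2–C1'. Enolate 7 displaces iodide on this complex and C–C reductive elimination forms C2–C3; no ring closes and no stereocentre is created. The closest known reaction type is the palladium-catalysed carbonylative α-arylation of aryl methyl ketones with aryl iodides to 1,3-diketones. Diketone 8 is more acidic than 4 and is held as its chelated sodium enolate by the second equivalent of base, which protects it from a second aroylation and drives turnover. The step needs C-aroylation to win over direct α-arylation, O-aroylation and capture of the aroyl complex by the silylamide. CO pressure and the wide-bite-angle ligand (fast insertion, fast acyl reductive elimination) favour it, as does forming 7 before the catalyst is added. In the substrate, 4 can enolise only toward its methyl group, and its carbonyl, flanked by two benzyloxy groups, acts only as part of the nucleophile and never has to be attacked. The electron-rich iodide 5 gives an aroyl complex that should resist decarbonylation.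

Step 5
Reactants: 8 1-[2,4,6-tris(benzyloxy)-3,5-dimethoxyphenyl]-3-(3,4,5-trimethoxyphenyl)propane-1,3-dione
Product: 9 1-(2,4,6-trihydroxy-3,5-dimethoxyphenyl)-3-(3,4,5-trimethoxyphenyl)propane-1,3-dione
Conditions: H2 (1 atm), 10% Pd/C, EtOAc/MeOH, rt; crude product kept under argon
Reagents that add atoms: none
Why: Hydrogenolysis of aryl benzyl ethers; at one atmosphere and room temperature the enolised aryl diketone and the methyl ethers should not be touched.

Step 6
Reactants: 9 1-(2,4,6-trihydroxy-3,5-dimethoxyphenyl)-3-(3,4,5-trimethoxyphenyl)propane-1,3-dione
Product: 11 5,7-dihydroxy-6,8-dimethoxy-2-(3,4,5-trimethoxyphenyl)-4H-chromen-4-one (5,7-dihydroxy-6,8,3',4',5'-pentamethoxyflavone), via 2-hydroxyflavanone hemiketal 10 (not isolated)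
Conditions: H2SO4 (cat.), AcOH, 80 °C, argon
Reagents that add atoms: none
Why: Acid-catalysed cyclodehydration of an ortho-hydroxyaryl 1,3-diketone: an ortho hydroxyl adds to the ring B carbonyl (6-exo-trig) to give hemiketal 10, which loses water to the pyranone; the two ortho hydroxyls are equivalent, so one flavone results, and a Wessely–Moser reopening would be degenerate.

## Compound list

1 | 1,3,5-tris(benzyloxy)benzene | c1ccc(COc2cc(OCc3ccccc3)cc(OCc3ccccc3)c2)cc1 | starting material
2 | 1-[2,4,6-tris(benzyloxy)phenyl]ethanone | CC(=O)c1c(OCc2ccccc2)cc(OCc2ccccc2)cc1OCc1ccccc1 | intermediate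
3 | 1-[2,4,6-tris(benzyloxy)-3,5-dibromophenyl]ethanone | CC(=O)c1c(OCc2ccccc2)c(Br)c(OCc2ccccc2)c(Br)c1OCc1ccccc1 | intermediate
4 | 1-[2,4,6-tris(benzyloxy)-3,5-dimethoxyphenyl]ethanone | CC(=O)c1c(OCc2ccccc2)c(OC)c(OCc2ccccc2)c(OC)c1OCc1ccccc1 | intermediate
5 | 5-iodo-1,2,3-trimethoxybenzene | COc1cc(I)cc(OC)c1OC | starting material
6 | carbon monoxide | [C-]#[O+] | starting material
7 | sodium 1-[2,4,6-tris(benzyloxy)-3,5-dimethoxyphenyl]ethen-1-olate | [Na+].C=C([O-])c1c(OCc2ccccc2)c(OC)c(OCc2ccccc2)c(OC)c1OCc1ccccc1 | intermediate (not isolated)
8 | 1-[2,4,6-tris(benzyloxy)-3,5-dimethoxyphenyl]-3-(3,4,5-trimethoxyphenyl)propane-1,3-dione | COc1cc(C(=O)CC(=O)c2c(OCc3ccccc3)c(OC)c(OCc3ccccc3)c(OC)c2OCc2ccccc2)cc(OC)c1OC | intermediate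
9 | 1-(2,4,6-trihydroxy-3,5-dimethoxyphenyl)-3-(3,4,5-trimethoxyphenyl)propane-1,3-dione | COc1cc(C(=O)CC(=O)c2c(O)c(OC)c(O)c(OC)c2O)cc(OC)c1OC | intermediate
10 | 2,5,7-trihydroxy-6,8-dimethoxy-2-(3,4,5-trimethoxyphenyl)-2,3-dihydro-4H-chromen-4-one (racemic hemiketal) | COc1cc(C2(O)CC(=O)c3c(O)c(OC)c(O)c(OC)c3O2)cc(OC)c1OC | intermediate (not isolated)
11 | 5,7-dihydroxy-6,8-dimethoxy-2-(3,4,5-trimethoxyphenyl)-4H-chromen-4-one | COc1cc(-c2cc(=O)c3c(O)c(OC)c(O)c(OC)c3o2)cc(OC)c1OC | target

## Step count and risks

Total: 6 steps. Longest linear sequence: 6 steps (1 to 11).

**Step 4 (key step).** The crowded enolate 7 may bind slowly to the aroyl palladium complex. That would leave room for direct α-arylation without CO uptake, O-aroylation, capture of the aroyl group by the silylamide, or a second aroylation of the diketonate. Fallback: a crossed Claisen condensation, which forms only C2–C3 and buys C2 already attached to ring B. It sets out from 4, which is deprotonated with LiN(SiMe3)2 in THF at −78 °C and treated with commercial methyl 3,4,5-trimethoxybenzoate while warming to room temperature. It returns to the route at 8 and makes no new compound.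

**Step 3.** Substitution at bromides flanked by two benzyloxy groups may be slow. Hydrodebromination, stalling after the first methoxy group, or nucleophilic loss of a benzyl group ortho to the acetyl group could then compete. Fallback: from 3, palladium-catalysed hydroxylation (Pd2(dba)3, 2-di-tert-butylphosphino-2',4',6'-triisopropylbiphenyl, KOH, dioxane/water, 100 °C) to 1-[2,4,6-tris(benzyloxy)-3,5-dihydroxyphenyl]ethanone F1. O-Methylation with iodomethane and K2CO3 in acetone then rejoins the route at 4.

**Step 1.** The trifluoroacetic acid formed during the acylation may cleave a benzyl ether or shift a benzyl group onto the ring, and the acylation itself may be slow at a position flanked by two benzyloxy groups. Fallback: build the acetyl group in two carbon–carbon bond formations under non-acidic or buffered conditions. From 1, Vilsmeier–Haack formylation (POCl3, DMF, 0 °C to rt; then water) should give 2,4,6-tris(benzyloxy)benzaldehyde F2. Addition of MeMgBr in THF at 0 °C (aq. NH4Cl work-up) should give racemic 1-[2,4,6-tris(benzyloxy)phenyl]ethan-1-ol F3. Oxidation with Dess–Martin periodinane buffered with NaHCO3 in CH2Cl2 then rejoins the route at 2.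

**Step 2.** Bromination may go to the acetyl methyl group, or the second nuclear bromination may stall on the deactivated, twisted monobromide. Fallback: reverse the order, so that no ketone is present while the ring is brominated and methoxylated. From 1, N-bromosuccinimide (2.0 equiv) in MeCN at 0 °C should give 1,3,5-tris(benzyloxy)-2,4-dibromobenzene F4. Copper-catalysed methoxylation (NaOMe, CuBr, DMF, 110 °C) should give 1,3,5-tris(benzyloxy)-2,4-dimethoxybenzene F5. Acetylation of its single free position with AcOH and (CF3CO)2O in CH2Cl2, as in step 1, then rejoins the route at 4.

**Step 5.** The benzylic carbonyl or the enol may be over-reduced, and the electron-rich triol may be oxidised during filtration and handling. Fallback: non-reductive debenzylation of 8 with BCl3 and pentamethylbenzene as cation scavenger in CH2Cl2 at −78 °C, followed by aqueous work-up. It returns to the route at 9 and makes no new compound.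

## Further compounds

F0 | step 4 | none | none
F1 | step 3 | 1-[2,4,6-tris(benzyloxy)-3,5-dihydroxyphenyl]ethanone | CC(=O)c1c(OCc2ccccc2)c(O)c(OCc2ccccc2)c(O)c1OCc1ccccc1
F2 | step 1 | 2,4,6-tris(benzyloxy)benzaldehyde | O=Cc1c(OCc2ccccc2)cc(OCc2ccccc2)cc1OCc1ccccc1
F3 | step 1 | 1-[2,4,6-tris(benzyloxy)phenyl]ethan-1-ol (racemic) | CC(O)c1c(OCc2ccccc2)cc(OCc2ccccc2)cc1OCc1ccccc1
F4 | step 2 | 1,3,5-tris(benzyloxy)-2,4-dibromobenzene | Brc1c(OCc2ccccc2)cc(OCc2ccccc2)c(Br)c1OCc1ccccc1
F5 | step 2 | 1,3,5-tris(benzyloxy)-2,4-dimethoxybenzene | COc1c(OCc2ccccc2)cc(OCc2ccccc2)c(OC)c1OCc1ccccc1
F0 | step 5 | none | none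
A1 | alternative 1 | 7-tert-butoxy-5,8-dihydroxy-6-methoxy-2-(3,4,5-trimethoxyphenyl)-4H-chromen-4-one | COc1cc(-c2cc(=O)c3c(O)c(OC)c(OC(C)(C)C)c(O)c3o2)cc(OC)c1OC
A2 | alternative 1 | 2-tert-butoxy-4-hydroxy-3-methoxy-4-[4-oxo-6-(3,4,5-trimethoxyphenyl)-4H-pyran-3-yl]cyclobut-2-en-1-one (racemic) | COC1=C(OC(C)(C)C)C(=O)C1(O)c1coc(-c2cc(OC)c(OC)c(OC)c2)cc1=O
A3 | alternative 2 | 3-[2,4,6-tris(benzyloxy)-3,5-dimethoxyphenyl]-5-(3,4,5-trimethoxyphenyl)isoxazole | COc1cc(-c2cc(-c3c(OCc4ccccc4)c(OC)c(OCc4ccccc4)c(OC)c3OCc3ccccc3)no2)cc(OC)c1OC
A4 | alternative 2 | 2,4,6-tris(benzyloxy)-3,5-dimethoxybenzonitrile oxide | [O-][N+]#Cc1c(OCc2ccccc2)c(OC)c(OCc2ccccc2)c(OC)c1OCc1ccccc1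
A5 | alternative 2 | 5-ethynyl-1,2,3-trimethoxybenzene | C#Cc1cc(OC)c(OC)c(OC)c1
A6 | alternative 3 | 7-(benzyloxy)-6,8-dimethoxy-4-oxo-2-(3,4,5-trimethoxyphenyl)-4H-chromen-5-yl pivalate | COc1cc(-c2cc(=O)c3c(OC(=O)C(C)(C)C)c(OC)c(OCc4ccccc4)c(OC)c3o2)cc(OC)c1OC
A7 | alternative 3 | 3-(benzyloxy)-2,4-dimethoxy-5-{[(trifluoromethyl)sulfonyl]oxy}-6-(trimethylsilyl)phenyl 2,2-dimethylpropanoate | CC(C)(C)C(=O)Oc1c(OC)c(OCc2ccccc2)c(OC)c(OS(=O)(=O)C(F)(F)F)c1[Si](C)(C)C
A8 | alternative 3 | 3-(3,4,5-trimethoxyphenyl)prop-2-ynoic acid | COc1cc(C#CC(=O)O)cc(OC)c1OC
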